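The 2H-chromene is cut at its C3=C4 double bond. C3–C2 and C4–C4a are made together by a catalytic asymmetric oxa-Povarov reaction, a formal inverse-electron-demand [4+2] cycloaddition. One partner is an O-aryl oxocarbenium ion (cationic 2-oxadiene C4a=C8a–O1=C2), released from a mixed phenoxy acetal of ring A and the C2 aryl aldehyde. The other is an (E)-β-ethoxystyrene that already carries the whole chalcone. The step exploits C3 and C4 being the two carbons of a masked arylacetaldehyde enol ether: nucleophilic C3 meets C2, electrophilic C4 meets ring A carbon C4a. Loss of ethanol then gives ring C with C2 as the only stereocentre. All phenols travel as TBS ethers, removed last.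

Key step: step 7

Remark: chromene numbering is O1, C2, C3, C4, C4a, C5 to C8, C8a; ring A is the benzo ring, ring B the aryl on C2, ring C the pyran ring, ring D the phenol ring on C3, ring E the resorcinol ring of the ketone; C2 of the target is (S) (O1 > C3 > ring B > H); TBS = tert-butyldimethylsilyl.

Step 1
Reactants: 1 3-bromo-4-hydroxybenzaldehyde; 2 (E)-2-ethoxyvinylboronic acid pinacol ester
Product: 3 3-[(E)-2-ethoxyethenyl]-4-hydroxybenzaldehyde
Conditions: PdCl2(dppf) (3 mol %), K2CO3, 1,4-dioxane/H2O, 80 °C; work-up at pH 7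
Reagents that add atoms: none
Why: Suzuki–Miyaura coupling transfers the alkenyl group with retention of the (E) geometry, tolerates the free phenol and the aldehyde, and the enol ether is stable to the basic medium as long as acid is avoided on work-up.

Step 2
Reactants: 3 3-[(E)-2-ethoxyethenyl]-4-hydroxybenzaldehyde; 4 2,4-dihydroxyacetophenone
Product: 5 (E)-1-(2,4-dihydroxyphenyl)-3-{3-[(E)-2-ethoxyethenyl]-4-hydroxyphenyl}prop-2-en-1-one
Conditions: KOH (aq., excess), EtOH, rt to 40 °C; then AcOH to pH 6 at 0 °C
Reagents that add atoms: none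
Why: Claisen–Schmidt condensation (aldol addition, then E1cB dehydration) should give the conjugated (E)-enone as the thermodynamic isomer, the enol ether being inert to hydroxide and the strongly basic medium keeping the hydroxychalcone open.

Step 3
Reactants: 5 (E)-1-(2,4-dihydroxyphenyl)-3-{3-[(E)-2-ethoxyethenyl]-4-hydroxyphenyl}prop-2-en-1-one
Product: 6 (E)-1-[2,4-bis(tert-butyldimethylsilyloxy)phenyl]-3-{4-(tert-butyldimethylsilyloxy)-3-[(E)-2-ethoxyethenyl]phenyl}prop-2-en-1-one
Conditions: TBSCl (excess), imidazole, DMAP (cat.), DMF, rt to 45 °C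
Reagents that add atoms: tert-butyldimethylsilyl chloride (TBSCl), CC(C)(C)[Si](C)(C)Cl
Why: Phenol silylation with TBSCl and imidazole, with DMAP and warming for the hydrogen-bonded OH ortho to the ketone, should mask every acidic OH before the acid-catalysed key step and leaves enol ether and enone untouched.

Step 4
Reactants: 7 4-(tert-butyldimethylsilyloxy)benzaldehyde
Product: 8 1-(dimethoxymethyl)-4-(tert-butyldimethylsilyloxy)benzene
Conditions: HC(OMe)3, PPTS (cat.), MeOH, rt; Et3N quench
Reagents that add atoms: trimethyl orthoformate, COC(OC)OC; methanol, CO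
Why: Acid-catalysed acetalisation driven by the orthoformate as water scavenger should proceed cleanly, because aryl TBS ethers withstand mild acid in methanol.

Step 5
Reactants: 9 resorcinol
Product: 10 3-(tert-butyldimethylsilyloxy)phenol
Conditions: TBSCl (1 equiv), imidazole, DMF, 0 °C to rt, resorcinol in threefold excess
Reagents that add atoms: tert-butyldimethylsilyl chloride (TBSCl), CC(C)(C)[Si](C)(C)Cl
Why: Statistical mono-silylation of a symmetrical diphenol, where the excess of resorcinol should suppress the bis-ether and the mono-ether is separated by chromatography.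

Step 6
Reactants: 8 1-(dimethoxymethyl)-4-(tert-butyldimethylsilyloxy)benzene; 10 3-(tert-butyldimethylsilyloxy)phenol
Product: 12 1-(tert-butyldimethylsilyloxy)-3-{methoxy[4-(tert-butyldimethylsilyloxy)phenyl]methoxy}benzene (racemic mixed acetal), via chloro ether 11 (not isolated)
Conditions: AcCl, Zn(OAc)2 (cat.), CH2Cl2, 0 °C to rt; then 10, iPr2NEt, −20 °C to rt; Et3N-deactivated silica
Reagents that add atoms: none
Why: Acetal–acyl chloride exchange gives the α-chloro ether, which the phenol O-alkylates in the presence of the amine base by an SN1-like substitution of the kind used for alkoxymethyl ether formation, the base excluding the acid that would cause C-benzylation.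

Step 7
Reactants: 12 racemic mixed acetal; 6 (E)-1-[2,4-bis(tert-butyldimethylsilyloxy)phenyl]-3-{4-(tert-butyldimethylsilyloxy)-3-[(E)-2-ethoxyethenyl]phenyl}prop-2-en-1-one
Product: 14 (E)-1-[2,4-bis(tert-butyldimethylsilyloxy)phenyl]-3-{4-(tert-butyldimethylsilyloxy)-3-[(2S)-7-(tert-butyldimethylsilyloxy)-2-(4-(tert-butyldimethylsilyloxy)phenyl)-2H-chromen-3-yl]phenyl}prop-2-en-1-one, via 4-ethoxychroman cycloadduct 13 (not isolated)
Conditions: chiral BINOL-derived N-triflyl imidodiphosphorimidate Brønsted acid (5 mol %, antipode and 3,3'-aryl groups chosen by screening for the (S) product), 5 Å molecular sieves, toluene, −60 °C to −20 °C; then 0 °C; Et3N quench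
Reagents that add atoms: none
Why: Proposed new method: the chiral acid ionises 12 by loss of methanol to the (E)-O-aryl oxocarbenium ion (C4a=C8a–O1=C2) held as a contact ion pair by the confined chiral anion; the nucleophilic, aryl-bearing β-carbon of enol ether 6 adds to C2 (C3–C2 bond), and the O-ethyl oxocarbenium ion so formed at C4 is captured by ring A at the carbon ortho to O1 and para to the silyloxy group (C4–C4a bond), a stepwise formal inverse-electron-demand [4+2] cycloaddition. The closest known reactions are the SnCl4-promoted oxa-Povarov reaction of mixed phenoxy acetals with alkenes (racemic), the chiral-phosphoric-acid Povarov reaction of N-aryl imines with enol ethers and enecarbamates, and imidodiphosphorimidate-catalysed additions to oxocarbenium ion pairs. Ring C is closed in the second bond formation by a 6-exo-trig Friedel–Crafts attack of ring A on the exocyclic C4=O+ bond. The only lasting stereocentre, C2, is set in the first C–C bond formation by the chiral counteranion, which shields one enantiotopic face of the oxocarbenium ion; C3 and C4 are transient and vanish when acid-induced E1 loss of ethanol from the C4 benzylic cation (stabilised by O1 and the para silyloxy group) gives the C3=C4 double bond without touching C2. Regioselectivity (aryl on C3, not C4) follows from the polarity of the enol ether, site selectivity on ring A from the para-directing silyloxy group and the crowding of the other ortho position, and chemoselectivity from the enol ether being far more nucleophilic than the enone or the silyl ethers.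

Step 8
Reactants: 14 penta-TBS (2S)-chromene chalcone
Product: 15 (E)-1-(2,4-dihydroxyphenyl)-3-{4-hydroxy-3-[(2S)-7-hydroxy-2-(4-hydroxyphenyl)-2H-chromen-3-yl]phenyl}prop-2-en-1-one
Conditions: TBAF, AcOH (1:1, excess), THF, 0 °C to rt
Reagents that add atoms: none
Why: Fluoride-mediated cleavage of aryl silyl ethers, where the acetic acid buffer keeps the liberated phenols protonated so that neither quinone-methide opening of ring C at C2 nor flavanone closure of the chalcone should occur and C2 stays (S).

Compound list
1 | 3-bromo-4-hydroxybenzaldehyde | O=Cc1ccc(O)c(Br)c1 | starting material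
2 | (E)-2-ethoxyvinylboronic acid pinacol ester | CCO/C=C/B1OC(C)(C)C(C)(C)O1 | starting material
3 | 3-[(E)-2-ethoxyethenyl]-4-hydroxybenzaldehyde | CCO/C=C/c1cc(C=O)ccc1O | intermediate
4 | 2,4-dihydroxyacetophenone | CC(=O)c1ccc(O)cc1O | starting material
5 | (E)-1-(2,4-dihydroxyphenyl)-3-{3-[(E)-2-ethoxyethenyl]-4-hydroxyphenyl}prop-2-en-1-one | CCO/C=C/c1cc(/C=C/C(=O)c2ccc(O)cc2O)ccc1O | intermediate
6 | (E)-1-[2,4-bis(tert-butyldimethylsilyloxy)phenyl]-3-{4-(tert-butyldimethylsilyloxy)-3-[(E)-2-ethoxyethenyl]phenyl}prop-2-en-1-one | CCO/C=C/c1cc(/C=C/C(=O)c2ccc(O[Si](C)(C)C(C)(C)C)cc2O[Si](C)(C)C(C)(C)C)ccc1O[Si](C)(C)C(C)(C)C | intermediate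
7 | 4-(tert-butyldimethylsilyloxy)benzaldehyde | CC(C)(C)[Si](C)(C)Oc1ccc(C=O)cc1 | starting material
8 | 1-(dimethoxymethyl)-4-(tert-butyldimethylsilyloxy)benzene | COC(OC)c1ccc(O[Si](C)(C)C(C)(C)C)cc1 | intermediate
9 | resorcinol | Oc1cccc(O)c1 | starting material
10 | 3-(tert-butyldimethylsilyloxy)phenol | CC(C)(C)[Si](C)(C)Oc1cccc(O)c1 | intermediate
11 | 1-[chloro(methoxy)methyl]-4-(tert-butyldimethylsilyloxy)benzene (racemic, not isolated) | COC(Cl)c1ccc(O[Si](C)(C)C(C)(C)C)cc1 | intermediate
12 | 1-(tert-butyldimethylsilyloxy)-3-{methoxy[4-(tert-butyldimethylsilyloxy)phenyl]methoxy}benzene (racemic mixed acetal) | COC(Oc1cccc(O[Si](C)(C)C(C)(C)C)c1)c1ccc(O[Si](C)(C)C(C)(C)C)cc1 | intermediate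
13 | (E)-1-[2,4-bis(tert-butyldimethylsilyloxy)phenyl]-3-{4-(tert-butyldimethylsilyloxy)-3-[(2R,3R,4R)-4-ethoxy-7-(tert-butyldimethylsilyloxy)-2-(4-(tert-butyldimethylsilyloxy)phenyl)chroman-3-yl]phenyl}prop-2-en-1-one (2,3-trans-3,4-trans, expected major diastereomer, not isolated) | CCO[C@H]1c2ccc(O[Si](C)(C)C(C)(C)C)cc2O[C@@H](c2ccc(O[Si](C)(C)C(C)(C)C)cc2)[C@@H]1c1cc(/C=C/C(=O)c2ccc(O[Si](C)(C)C(C)(C)C)cc2O[Si](C)(C)C(C)(C)C)ccc1O[Si](C)(C)C(C)(C)C | intermediate
14 | (E)-1-[2,4-bis(tert-butyldimethylsilyloxy)phenyl]-3-{4-(tert-butyldimethylsilyloxy)-3-[(2S)-7-(tert-butyldimethylsilyloxy)-2-(4-(tert-butyldimethylsilyloxy)phenyl)-2H-chromen-3-yl]phenyl}prop-2-en-1-one | O=C(/C=C/c1ccc(O[Si](C)(C)C(C)(C)C)c(C2=Cc3ccc(O[Si](C)(C)C(C)(C)C)cc3O[C@H]2c2ccc(O[Si](C)(C)C(C)(C)C)cc2)c1)c1ccc(O[Si](C)(C)C(C)(C)C)cc1O[Si](C)(C)C(C)(C)C | intermediate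
15 | (E)-1-(2,4-dihydroxyphenyl)-3-{4-hydroxy-3-[(2S)-7-hydroxy-2-(4-hydroxyphenyl)-2H-chromen-3-yl]phenyl}prop-2-en-1-one | O=C(/C=C/c1ccc(O)c(C2=Cc3ccc(O)cc3O[C@H]2c2ccc(O)cc2)c1)c1ccc(O)cc1O | target

Total step count: 8. Longest linear sequence: 5 steps (steps 1, 2, 3, 7, 8).

Steps most likely to fail

Step 7 (proposed new method). The chiral anion may not discriminate the two faces of the acyclic O-aryl oxocarbenium ion. The strong acid may epimerise C2 by reversible opening of ring C, or protonate the enol ether faster than it ionises the acetal. The fallback uses known chemistry, sets out from 12 and 6 and comes back at 14. The oxa-Povarov reaction is run without stereocontrol with SnCl4 in CH2Cl2 at −78 °C, which should give the racemic 2,3-trans-3,4-trans 4-ethoxychroman F1. Brief warming with PPTS should eliminate ethanol to the racemic silylated chromene F2. Preparative chromatography on a chiral stationary phase then removes the (R)-configured chromene F3 and leaves 14.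

Step 2. The aldol addition may stall because the para-phenoxide deactivates the aldehyde and the ketone must react as a polyanion. The hydroxychalcone may partly close to the flavanone, and the ortho-hydroxystyryl ether may cyclise to a benzofuran during neutralisation. The fallback sets out from 1 and 4 and comes back at 5; it swaps the order so that the condensation can be run under acid, before the acid-labile enol ether exists. BF3·OEt2-mediated Claisen–Schmidt condensation of 1 with 4 in 1,4-dioxane at rt should give the bromo chalcone (E)-3-(3-bromo-4-hydroxyphenyl)-1-(2,4-dihydroxyphenyl)prop-2-en-1-one F4. Suzuki–Miyaura coupling of that bromo chalcone with 2 under the conditions of step 1 then gives 5.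

Step 6. Traces of HCl may ionise the very labile chloro ether or the mixed acetal, leading to Friedel–Crafts C-benzylation of the electron-rich phenol and to hydrolysis during chromatography. The fallback sets out from 8 and 10 and comes back at 14. The mixed acetal is not prepared separately: 8, 10 and 6 are combined with the acid catalyst of step 7 over 5 Å molecular sieves (three-component variant). Acid-catalysed acetal exchange then forms 12 only in the flask, where the more nucleophilic enol ether intercepts the oxocarbenium ion and the sequence of step 7 carries on to 14. This fallback makes no compound outside the list (F0).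

Further compounds
F1 | step 7 | racemic 2,3-trans-3,4-trans 4-ethoxychroman (racemate of 13) | CCOC1c2ccc(O[Si](C)(C)C(C)(C)C)cc2OC(c2ccc(O[Si](C)(C)C(C)(C)C)cc2)C1c1cc(/C=C/C(=O)c2ccc(O[Si](C)(C)C(C)(C)C)cc2O[Si](C)(C)C(C)(C)C)ccc1O[Si](C)(C)C(C)(C)C
F2 | step 7 | racemic silylated chromene (racemate of 14) | O=C(/C=C/c1ccc(O[Si](C)(C)C(C)(C)C)c(C2=Cc3ccc(O[Si](C)(C)C(C)(C)C)cc3OC2c2ccc(O[Si](C)(C)C(C)(C)C)cc2)c1)c1ccc(O[Si](C)(C)C(C)(C)C)cc1O[Si](C)(C)C(C)(C)C
F3 | step 7 | (R)-configured chromene (enantiomer of 14) | O=C(/C=C/c1ccc(O[Si](C)(C)C(C)(C)C)c(C2=Cc3ccc(O[Si](C)(C)C(C)(C)C)cc3O[C@@H]2c2ccc(O[Si](C)(C)C(C)(C)C)cc2)c1)c1ccc(O[Si](C)(C)C(C)(C)C)cc1O[Si](C)(C)C(C)(C)C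
F4 | step 2 | (E)-3-(3-bromo-4-hydroxyphenyl)-1-(2,4-dihydroxyphenyl)prop-2-en-1-one | O=C(/C=C/c1ccc(O)c(Br)c1)c1ccc(O)cc1O
F0 | step 6 | none | none
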